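The earlier runs and the new flask come from a simulation with constants of no real substance; scatter was added.

The number to start from is 1.50: that is how many times the target of the dawn run the summer run holds at 0.46 h, although its [substrate] charge went from 50.0 mM to 150 mM.

all flasks: free catalyst 0.250 mM

|  | substrate | partner | target | time |
|---|---|---|---|---|
| dawn | 50.0 mM | 50.0 mM |  |  |
| winter | 20.0 mM | 20.0 mM |  |  |
| summer | 150 mM | 50.0 mM |  |  |
| autumn | 50.0 mM | 100 mM |  |  |
| spring | 50.0 mM | 50.0 mM | 15.0 mM | 3.2 h |

- dawn run (time / h: [target] / mM): 0.13: 1.3; 0.24: 2.3; 0.46: 4.8; 0.88: 7.9; 1.7: 13.1; 3.2: 18.5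
- winter run (time / h: [target] / mM): 0.13: 0.1; 0.24: 0.1; 0.46: 1.3; 0.88: 1.9; 1.7: 4.1; 3.2: 6.0
- summer run (time / h: [target] / mM): 0.13: 2.0; 0.24: 4.3; 0.46: 7.2; 0.88: 12.5; 1.7: 19.7; 3.2: 28.2
- autumn run (time / h: [target] / mM): 0.13: 2.8; 0.24: 4.6; 0.46: 9.1; 0.88: 14.7; 1.7: 22.3; 3.2: 29.6

(each reading ± 0.3 mM)

- apparent order in [substrate] of the starting rate, round the charge of the dawn run (the rate where two percent of its substrate have turned into target) (one fixed amount of target, the same in the runs compared)
- apparent order in [partner] of the starting rate, round the charge of the dawn run (the rate where two percent of its substrate have turned into target)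
- target in the spring run at 3.2 h, as a share of the substrate charged

- Overall: substrate + partner -> target, with free catalyst as catalyst.
- Constant volume, constant temperature.
- What is held in complexes is read along with the free species.
- "The second partner" is partner.
- An order is taken over about fifteen percent of the charge, up and down.
- A share of target counts the target that was charged too.

First, does the partner act in proportion? At that same time the autumn run, with 100 mM of partner against dawn's 50.0 mM, holds 1.90 times dawn's target. In logarithms that reads as an order in [partner] of 0.923, so we take first order, given a scatter of 0.3 mM.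

Then, what is the order in [substrate]? The same logarithms give 0.369, but that is a mean over the whole span, not the order at dawn's charge. We assume the simplest bending curve, with the rate proportional to [substrate]/(H + [substrate]). Here H, the half-ceiling charge (the Michaelis constant), is the [substrate] at which the rate stands at half its ceiling for a fixed [partner]. The ratio reads 50.0 mM, and the local order is H/(H + [substrate]), so 0.500 at dawn's charge.

Last, what does charged target do in the spring run? Dawn's early rate reads 10.4 mM h⁻¹. Between 1.7 h and 3.2 h, around 15.8 mM of target, near spring's charge, dawn's rate reads 3.60 mM h⁻¹. With H and first order in [partner], the depleted charge predicts 5.80 mM h⁻¹, which leaves a factor 0.621. We hold that factor flat in spring and suppose spring makes about 15.8 mM, so its mean charge is down by half of that. This gives a mean rate of 4.99 mM h⁻¹, 16.0 mM in 3.2 h, and a share of 61.9%.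

The forecast, which reads the later shortfall as “product inhibition”, says 0.55 (0.35 to 0.8) for the order in [substrate], 1 (0.8 to 1.2) for the order in [partner] and 60% (54% to 67%) for the share in the spring run, and our share stands higher than its figure.

The flask gives 0.54 for the order in [substrate], 1.0 for the order in [partner] and 59.8% for the share in the spring run.

    free catalyst + substrate ⇌ catalyst-substrate complex, settled at all times (18.40 M⁻¹)
    catalyst-substrate complex + partner → target + free catalyst (1768 M⁻¹ h⁻¹)
    free catalyst + target → spent catalyst + target (31.14 M⁻¹ h⁻¹)

The fit with these steps leaves a root mean square residual of 1.2 in units of the scatter, and the fit with the main steps alone leaves 3.7. Our H put the order at dawn's charge at 0.500, beside the flask's 0.54. Carried to the winter run from dawn's 10 mM h⁻¹, where two percent of dawn's substrate have turned, H and first order in [partner] give 2.34 mM h⁻¹, and the winter run stands at 2.2 mM h⁻¹.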